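**Retrosynthetic overview**

- The target is a furofuran with an exo guaiacyl group at C7 (R), an endo syringyl group at C7' (S), ring-fusion centres C8 (S) and C8' (S), and a threo (7''R,8''R) syringylglycerol unit bound as an 8''-O-4' ether.
- Last skeletal bond, C7'–aryl: a side-chain-bearing syringyllithium adds to a cis-fused bicyclic lactone, and exo-face hydride reduction of the hemiketal fixes the endo aryl group.
- Feature on which the strategy rests: ring A (O1, C7, C8, C8', C9') is a 2-aryl tetrahydrofuran with one-carbon branches C9 on C8 and C7' on C8'. It is cut at O1–C7 and C8–C8' into racemic vinylethylene carbonate (an O–CH2–CH(vinyl) dipole) and a guaiacyl nitroacrylate, joined under zerovalent palladium with a chiral phosphoramidite.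
- Side chain: an Evans syn glycolate aldol sets C7'' and C8''.
- Ring order: ring A first, then the lactone ring, which becomes ring B after aryl addition and reduction.

Key step: step 2

Remarks on the chemistry:
- Lignan numbering is used: C7–C9 for the guaiacylpropane unit, C7'–C9' for the syringylpropane unit of the furofuran, C7''–C9'' for the glycerol side chain; O1 and O2 are the oxygens of rings A and B.
- Assumption: the sense of induction of the phosphoramidite cannot be assigned with certainty on paper. The (Sa,S,S) antipode is written; the mirror-image ligand is used if a test reaction shows that it is the one giving the (4S) vinyl centre.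
- O-Benzylvanillin and O-benzylsyringaldehyde are catalogue compounds and are purchased.
- TBS = tert-butyldimethylsilyl.

**Route**

Step 1
Reactants: 1 4-(benzyloxy)-3-methoxybenzaldehyde; 2 methyl nitroacetate
Product: 3 methyl (Z)-3-[4-(benzyloxy)-3-methoxyphenyl]-2-nitroprop-2-enoate
Conditions: TiCl4 (2 equiv), N-methylmorpholine (4 equiv), THF, 0 °C to rt
Reagents that add atoms: none
Why: TiCl4/amine-mediated Knoevenagel condensation, in which the titanium nitronate of 2 adds to the activated aldehyde and the aldolate eliminates irreversibly to the conjugated nitroacrylate; any E isomer is carried along because the alkene geometry is not transferred to a stereocentre.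

Step 2
Reactants: 3 methyl (Z)-3-[4-(benzyloxy)-3-methoxyphenyl]-2-nitroprop-2-enoate; 4 vinylethylene carbonate (racemic, 1.5 equiv)
Product: 5 methyl (2S,3S,4S)-2-[4-(benzyloxy)-3-methoxyphenyl]-3-nitro-4-vinyltetrahydrofuran-3-carboxylate
Conditions: Pd2(dba)3·CHCl3 (2.5 mol%), (Sa,S,S)-O,O'-(1,1'-binaphthyl-2,2'-diyl) N,N-bis(1-phenylethyl)phosphoramidite (10 mol%), THF, 0 °C to rt
Reagents that add atoms: none
Why: Zerovalent palladium ionises racemic 4 with loss of CO2 to a zwitterionic π-allylpalladium alkoxide whose diastereomeric forms interconvert by π–σ–π isomerisation; the alkoxide adds reversibly to the aryl-bearing β-carbon of 3 (oxa-Michael, O1–C7) and the nitronate carbon then attacks the internal allyl terminus (C8–C8'), releasing the catalyst. The closest known reaction type is the palladium-catalysed decarboxylative [3+2] cycloaddition of vinylethylene carbonates with doubly activated alkenes. Ring A closes in the allylic alkylation as a 5-exo attack on the allyl unit with the vinyl group left exocyclic, since attack at the distal terminus would need a seven-membered ring. C8' is set by the chiral ligand, which selects the allyl face in the C–C bond-forming step (dynamic kinetic asymmetric transformation of racemic 4); C7 is set relative to C8' in the same ring closure, where the reversible oxa-Michael step should let the nitronate diastereomers funnel through the transition state with aryl pseudo-equatorial and trans to vinyl; the quaternary C8 is drawn provisionally and its configuration is of no consequence because step 3 erases it. The step needs branched regioselectivity, the 2,4-trans relationship and high enantiomeric excess: the two acceptor groups on one carbon polarise 3 so that oxygen goes to the benzylic carbon and carbon to the nitro ester carbon, and the E/Z composition of 3 is irrelevant because the geometry is lost at the nitronate stage.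

Step 3
Reactants: 5 methyl (2S,3S,4S)-2-[4-(benzyloxy)-3-methoxyphenyl]-3-nitro-4-vinyltetrahydrofuran-3-carboxylate
Product: 6 methyl (2R,4S)-2-[4-(benzyloxy)-3-methoxyphenyl]-4-vinyltetrahydrofuran-3-carboxylate (both C3 epimers)
Conditions: Bu3SnH (3 equiv), AIBN (0.3 equiv), toluene, 90 °C
Reagents that add atoms: none
Why: Radical denitration of a tertiary α-nitro ester, in which the stannyl radical adds to the nitro oxygen, the C–N bond fragments to the ester-stabilised C8 radical and Bu3SnH caps it; both C3 epimers of 5 converge on the same radical, hydrogen delivery anti to the aryl group probably favours the 2,3-cis ester, and C7 and C8' are untouched.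

Step 4
Reactants: 6 methyl (2R,4S)-2-[4-(benzyloxy)-3-methoxyphenyl]-4-vinyltetrahydrofuran-3-carboxylate (both C3 epimers)
Product: 7 methyl (2R,3R,4S)-2-[4-(benzyloxy)-3-methoxyphenyl]-4-vinyltetrahydrofuran-3-carboxylate
Conditions: NaOMe (0.3 equiv), MeOH, rt to 50 °C; minor epimer resubjected
Reagents that add atoms: none
Why: Thermodynamic epimerisation through the ester enolate (methoxide matched to the methyl ester) should place the ester trans to the larger 2-aryl neighbour and therefore cis to the vinyl group, which sets C8; expulsion of O1 from the enolate is the reverse of a 5-endo-trig closure and is expected to be slow.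

Step 5
Reactants: 7 methyl (2R,3R,4S)-2-[4-(benzyloxy)-3-methoxyphenyl]-4-vinyltetrahydrofuran-3-carboxylate
Product: 8 [(2R,3S,4S)-2-[4-(benzyloxy)-3-methoxyphenyl]-4-vinyltetrahydrofuran-3-yl]methanol
Conditions: LiAlH4, THF, 0 °C
Reagents that add atoms: none
Why: Standard LiAlH4 reduction of a methyl ester to the primary alcohol (C9–OH); the benzyl ether and vinyl group are inert and no stereocentre is touched.

Step 6
Reactants: 8 [(2R,3S,4S)-2-[4-(benzyloxy)-3-methoxyphenyl]-4-vinyltetrahydrofuran-3-yl]methanol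
Product: 11 (1S,5S,6R)-6-[4-(benzyloxy)-3-methoxyphenyl]-3,7-dioxabicyclo[3.3.0]octan-2-ol (anomers), via vicinal diol 9 (not isolated), via hydroxy aldehyde 10 (not isolated)
Conditions: K2OsO4·2H2O (2 mol%), NaIO4 (4 equiv), 2,6-lutidine (2 equiv), dioxane/H2O (3:1), rt
Reagents that add atoms: sodium periodate, [Na+].[O-]I(=O)(=O)=O (terminal oxidant; the new oxygen at C7' is delivered through the osmium catalyst, O.O.[K+].[K+].[O-][Os](=O)(=O)[O-])
Why: Lemieux–Johnson oxidation turns the vinyl group into the C7' aldehyde without exposing the electron-rich arene to ozone, and the cis C9 hydroxyl closes onto it as a five-membered lactol, which only the 3,4-cis isomer can do, so residual C8 epimer is also purged.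

Step 7
Reactants: 11 (1S,5S,6R)-6-[4-(benzyloxy)-3-methoxyphenyl]-3,7-dioxabicyclo[3.3.0]octan-2-ol
Product: 12 (1S,5S,6R)-6-[4-(benzyloxy)-3-methoxyphenyl]-3,7-dioxabicyclo[3.3.0]octan-2-one
Conditions: (n-Pr)4N[RuO4] (5 mol%), N-methylmorpholine N-oxide (1.5 equiv), 4 Å molecular sieves, CH2Cl2, rt
Reagents that add atoms: none
Why: Ley–Griffith oxidation of a lactol to the γ-lactone under neutral conditions, which leaves the benzylic ether C7–O1 and the α-centre C8' untouched.

Step 8
Reactants: 13 4-bromo-2,6-dimethoxyphenol; 14 ethyl bromoacetate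
Product: 15 ethyl 2-(4-bromo-2,6-dimethoxyphenoxy)acetate
Conditions: K2CO3, acetone, reflux
Reagents that add atoms: none
Why: Williamson O-alkylation (SN2) of the hindered but acidic phenol with an activated primary bromide.

Step 9
Reactants: 15 ethyl 2-(4-bromo-2,6-dimethoxyphenoxy)acetate
Product: 16 2-(4-bromo-2,6-dimethoxyphenoxy)acetic acid
Conditions: LiOH, THF/H2O, rt; then 1 M HCl
Reagents that add atoms: lithium hydroxide, [Li+].[OH-]
Why: Saponification of an unhindered ethyl ester by acyl–oxygen cleavage.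

Step 10
Reactants: 16 2-(4-bromo-2,6-dimethoxyphenoxy)acetic acid; 17 (S)-4-benzyloxazolidin-2-one
Product: 19 (S)-4-benzyl-3-[2-(4-bromo-2,6-dimethoxyphenoxy)acetyl]oxazolidin-2-one, via mixed pivalic anhydride 18 (not isolated)
Conditions: t-BuCOCl, Et3N, THF, −20 °C; then LiCl, 17, −20 °C to rt
Reagents that add atoms: none
Why: Mixed-anhydride activation followed by LiCl-assisted N-acylation of the oxazolidinone, which attacks the less hindered aryloxyacetyl carbonyl.

Step 11
Reactants: 19 (S)-4-benzyl-3-[2-(4-bromo-2,6-dimethoxyphenoxy)acetyl]oxazolidin-2-one; 20 4-(benzyloxy)-3,5-dimethoxybenzaldehyde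
Product: 22 (S)-4-benzyl-3-[(2S,3R)-3-[4-(benzyloxy)-3,5-dimethoxyphenyl]-2-(4-bromo-2,6-dimethoxyphenoxy)-3-hydroxypropanoyl]oxazolidin-2-one, via Z dibutylboron enolate 21 (not isolated)
Conditions: Bu2BOTf (1.2 equiv), Et3N (1.4 equiv), CH2Cl2, −78 to 0 °C; 20, −78 to 0 °C; then pH 7 buffer, MeOH, 30% H2O2, 0 °C
Reagents that add atoms: none
Why: Evans syn glycolate aldol, in which soft enolisation gives the Z boron enolate and a closed Zimmerman–Traxler chair with the auxiliary shielding one enolate face should set (2S,3R), that is the threo C8''(R)/C7''(R) pair once the acyl carbon is reduced.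

Step 12
Reactants: 22 (S)-4-benzyl-3-[(2S,3R)-3-[4-(benzyloxy)-3,5-dimethoxyphenyl]-2-(4-bromo-2,6-dimethoxyphenoxy)-3-hydroxypropanoyl]oxazolidin-2-one
Product: 23 (1R,2R)-1-[4-(benzyloxy)-3,5-dimethoxyphenyl]-2-(4-bromo-2,6-dimethoxyphenoxy)propane-1,3-diol
Conditions: LiBH4, MeOH (1 equiv), THF, 0 °C
Reagents that add atoms: none
Why: Reductive cleavage of the N-acyloxazolidinone gives the primary alcohol C9'' and returns the auxiliary; neither stereocentre can epimerise under these conditions.

Step 13
Reactants: 23 (1R,2R)-1-[4-(benzyloxy)-3,5-dimethoxyphenyl]-2-(4-bromo-2,6-dimethoxyphenoxy)propane-1,3-diol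
Product: 24 (1R,2R)-1-[4-(benzyloxy)-3,5-dimethoxyphenyl]-2-(4-bromo-2,6-dimethoxyphenoxy)-1,3-bis(tert-butyldimethylsilyloxy)propane
Conditions: TBSOTf (2.5 equiv), 2,6-lutidine, CH2Cl2, −78 to 0 °C
Reagents that add atoms: tert-butyldimethylsilyl triflate, CC(C)(C)[Si](C)(C)OS(=O)(=O)C(F)(F)F
Why: Silylation of both hydroxyls with the silyl triflate masks the diol for the organolithium and Lewis acid steps without touching a stereocentre.

Step 14
Reactants: 24 (1R,2R)-1-[4-(benzyloxy)-3,5-dimethoxyphenyl]-2-(4-bromo-2,6-dimethoxyphenoxy)-1,3-bis(tert-butyldimethylsilyloxy)propane; 12 (1S,5S,6R)-6-[4-(benzyloxy)-3-methoxyphenyl]-3,7-dioxabicyclo[3.3.0]octan-2-one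
Product: 26 (1S,5S,6R)-6-[4-(benzyloxy)-3-methoxyphenyl]-2-{4-[(1R,2R)-1-[4-(benzyloxy)-3,5-dimethoxyphenyl]-1,3-bis(tert-butyldimethylsilyloxy)propan-2-yl]oxy-3,5-dimethoxyphenyl}-3,7-dioxabicyclo[3.3.0]octan-2-ol (C7' anomers), via aryllithium 25 (not isolated)
Conditions: n-BuLi (1.05 equiv to 24), THF, −78 °C; then 12 (0.85 equiv), −78 °C; aq. NH4Cl
Reagents that add atoms: none
Why: Bromine–lithium exchange followed by addition of the aryllithium to the lactone carbonyl C7' forms the C7'–aryl bond; the tetrahedral lithium alkoxide is stable at −78 °C, which prevents double addition, and the hemiketal carbon is not yet a fixed stereocentre.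

Step 15
Reactants: 26 hemiketal from step 14
Product: 27 (1S,2S,5S,6R)-6-[4-(benzyloxy)-3-methoxyphenyl]-2-{4-[(1R,2R)-1-[4-(benzyloxy)-3,5-dimethoxyphenyl]-1,3-bis(tert-butyldimethylsilyloxy)propan-2-yl]oxy-3,5-dimethoxyphenyl}-3,7-dioxabicyclo[3.3.0]octane
Conditions: Et3SiH (5 equiv), BF3·OEt2 (2 equiv), CH2Cl2, −78 to −40 °C; aq. NaHCO3
Reagents that add atoms: none
Why: Ionic hydrogenation of a cyclic hemiketal, in which BF3·OEt2 generates the aryl-stabilised oxocarbenium ion of ring B and Et3SiH delivers hydride from the convex (exo) face of the cis-fused bicycle, placing the syringyl group endo (C7' S) as is general for 2-aryl-2-hydroxy-3,7-dioxabicyclo[3.3.0]octanes; low temperature should keep the kinetic endo product and the benzylic silyl ether intact.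

Step 16
Reactants: 27 bis-silyl ether from step 15
Product: 28 (1R,2R)-1-[4-(benzyloxy)-3,5-dimethoxyphenyl]-2-{4-[(1S,2S,5S,6R)-6-[4-(benzyloxy)-3-methoxyphenyl]-3,7-dioxabicyclo[3.3.0]octan-2-yl]-2,6-dimethoxyphenoxy}propane-1,3-diol
Conditions: Bu4NF (3 equiv), THF, 0 °C to rt; aq. NH4Cl
Reagents that add atoms: none
Why: Fluoride cleavage of both silyl ethers under non-acidic conditions, so the acid-labile endo benzylic ether at C7' is not epimerised.

Step 17
Reactants: 28 dibenzyl ether from step 16
Product: 29 target compound CNP0317965.1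
Conditions: H2 (1 atm), 10% Pd/C, EtOAc, rt, stopped when debenzylation is complete
Reagents that add atoms: none
Why: Hydrogenolysis of the two aryl benzyl ethers, which should be cleaved well before the dialkyl benzylic C–O bonds of rings A and B or the C7'' carbinol when the reaction is stopped at the uptake of two equivalents of hydrogen; no stereocentre is affected.

**Compound list**

1 | 4-(benzyloxy)-3-methoxybenzaldehyde (O-benzylvanillin) | COc1cc(C=O)ccc1OCc1ccccc1 | starting material
2 | methyl nitroacetate | COC(=O)C[N+](=O)[O-] | starting material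
3 | methyl (Z)-3-[4-(benzyloxy)-3-methoxyphenyl]-2-nitroprop-2-enoate | COC(=O)/C(=C/c1ccc(OCc2ccccc2)c(OC)c1)[N+](=O)[O-] | intermediate
4 | 4-vinyl-1,3-dioxolan-2-one (vinylethylene carbonate, racemic) | C=CC1COC(=O)O1 | starting material
5 | methyl (2S,3S,4S)-2-[4-(benzyloxy)-3-methoxyphenyl]-3-nitro-4-vinyltetrahydrofuran-3-carboxylate (C3 provisional) | COc1cc([C@@H]2OC[C@@H](C=C)[C@]2(C(=O)OC)[N+](=O)[O-])ccc1OCc1ccccc1 | intermediate
6 | methyl (2R,4S)-2-[4-(benzyloxy)-3-methoxyphenyl]-4-vinyltetrahydrofuran-3-carboxylate, both C3 epimers | COc1cc([C@@H]2OC[C@@H](C=C)C2C(=O)OC)ccc1OCc1ccccc1 | intermediate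
7 | methyl (2R,3R,4S)-2-[4-(benzyloxy)-3-methoxyphenyl]-4-vinyltetrahydrofuran-3-carboxylate | COc1cc([C@@H]2OC[C@@H](C=C)[C@H]2C(=O)OC)ccc1OCc1ccccc1 | intermediate
8 | [(2R,3S,4S)-2-[4-(benzyloxy)-3-methoxyphenyl]-4-vinyltetrahydrofuran-3-yl]methanol | COc1cc([C@@H]2OC[C@@H](C=C)[C@H]2CO)ccc1OCc1ccccc1 | intermediate
9 | 1-[(3S,4S,5R)-5-[4-(benzyloxy)-3-methoxyphenyl]-4-(hydroxymethyl)tetrahydrofuran-3-yl]ethane-1,2-diol (carbinol epimers) | COc1cc([C@@H]2OC[C@@H](C(O)CO)[C@H]2CO)ccc1OCc1ccccc1 | intermediate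
10 | (3S,4S,5R)-5-[4-(benzyloxy)-3-methoxyphenyl]-4-(hydroxymethyl)tetrahydrofuran-3-carbaldehyde | COc1cc([C@@H]2OC[C@@H](C=O)[C@H]2CO)ccc1OCc1ccccc1 | intermediate
11 | (1S,5S,6R)-6-[4-(benzyloxy)-3-methoxyphenyl]-3,7-dioxabicyclo[3.3.0]octan-2-ol (anomers) | COc1cc([C@@H]2OC[C@@H]3[C@H]2COC3O)ccc1OCc1ccccc1 | intermediate
12 | (1S,5S,6R)-6-[4-(benzyloxy)-3-methoxyphenyl]-3,7-dioxabicyclo[3.3.0]octan-2-one | COc1cc([C@@H]2OC[C@@H]3[C@H]2COC3=O)ccc1OCc1ccccc1 | intermediate
13 | 4-bromo-2,6-dimethoxyphenol | COc1cc(Br)cc(OC)c1O | starting material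
14 | ethyl bromoacetate | CCOC(=O)CBr | starting material
15 | ethyl 2-(4-bromo-2,6-dimethoxyphenoxy)acetate | CCOC(=O)COc1c(OC)cc(Br)cc1OC | intermediate
16 | 2-(4-bromo-2,6-dimethoxyphenoxy)acetic acid | OC(=O)COc1c(OC)cc(Br)cc1OC | intermediate
17 | (S)-4-benzyloxazolidin-2-one | O=C1N[C@@H](Cc2ccccc2)CO1 | starting material
18 | 2-(4-bromo-2,6-dimethoxyphenoxy)acetic pivalic anhydride | CC(C)(C)C(=O)OC(=O)COc1c(OC)cc(Br)cc1OC | intermediate
19 | (S)-4-benzyl-3-[2-(4-bromo-2,6-dimethoxyphenoxy)acetyl]oxazolidin-2-one | COc1cc(Br)cc(OC)c1OCC(=O)N1[C@@H](Cc2ccccc2)COC1=O | intermediate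
20 | 4-(benzyloxy)-3,5-dimethoxybenzaldehyde (O-benzylsyringaldehyde) | COc1cc(C=O)cc(OC)c1OCc1ccccc1 | starting material
21 | (Z)-dibutylboron enolate of 19 | CCCCB(CCCC)O/C(=C\Oc1c(OC)cc(Br)cc1OC)N1[C@@H](Cc2ccccc2)COC1=O | intermediate
22 | (S)-4-benzyl-3-[(2S,3R)-3-[4-(benzyloxy)-3,5-dimethoxyphenyl]-2-(4-bromo-2,6-dimethoxyphenoxy)-3-hydroxypropanoyl]oxazolidin-2-one | COc1cc(Br)cc(OC)c1O[C@H](C(=O)N1[C@@H](Cc2ccccc2)COC1=O)[C@H](O)c1cc(OC)c(OCc2ccccc2)c(OC)c1 | intermediate
23 | (1R,2R)-1-[4-(benzyloxy)-3,5-dimethoxyphenyl]-2-(4-bromo-2,6-dimethoxyphenoxy)propane-1,3-diol | COc1cc(Br)cc(OC)c1O[C@H](CO)[C@H](O)c1cc(OC)c(OCc2ccccc2)c(OC)c1 | intermediate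
24 | (1R,2R)-1-[4-(benzyloxy)-3,5-dimethoxyphenyl]-2-(4-bromo-2,6-dimethoxyphenoxy)-1,3-bis(tert-butyldimethylsilyloxy)propane | COc1cc(Br)cc(OC)c1O[C@H](CO[Si](C)(C)C(C)(C)C)[C@H](O[Si](C)(C)C(C)(C)C)c1cc(OC)c(OCc2ccccc2)c(OC)c1 | intermediate
25 | aryllithium from 24 (lithium in place of bromine) | [Li]c1cc(OC)c(O[C@H](CO[Si](C)(C)C(C)(C)C)[C@H](O[Si](C)(C)C(C)(C)C)c2cc(OC)c(OCc3ccccc3)c(OC)c2)c(OC)c1 | intermediate
26 | hemiketal: (1S,5S,6R)-6-[4-(benzyloxy)-3-methoxyphenyl]-2-aryl-3,7-dioxabicyclo[3.3.0]octan-2-ol, aryl = the side-chain-bearing syringyl group of 24, C7' anomers | COc1cc([C@@H]2OC[C@@H]3[C@H]2COC3(O)c2cc(OC)c(O[C@H](CO[Si](C)(C)C(C)(C)C)[C@H](O[Si](C)(C)C(C)(C)C)c3cc(OC)c(OCc4ccccc4)c(OC)c3)c(OC)c2)ccc1OCc1ccccc1 | intermediate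
27 | (7R,8S,7'S,8'S,7''R,8''R) furofuran with both phenols as benzyl ethers and the C7''/C9'' hydroxyls as TBS ethers | COc1cc([C@@H]2OC[C@@H]3[C@H]2CO[C@@H]3c2cc(OC)c(O[C@H](CO[Si](C)(C)C(C)(C)C)[C@H](O[Si](C)(C)C(C)(C)C)c3cc(OC)c(OCc4ccccc4)c(OC)c3)c(OC)c2)ccc1OCc1ccccc1 | intermediate
28 | (7R,8S,7'S,8'S,7''R,8''R) furofuran diol with both phenols as benzyl ethers | COc1cc([C@@H]2OC[C@@H]3[C@H]2CO[C@@H]3c2cc(OC)c(O[C@H](CO)[C@H](O)c3cc(OC)c(OCc4ccccc4)c(OC)c3)c(OC)c2)ccc1OCc1ccccc1 | intermediate
29 | CNP0317965.1 | COc1cc([C@@H]2OC[C@@H]3[C@H]2CO[C@@H]3c2cc(OC)c(O[C@H](CO)[C@H](O)c3cc(OC)c(O)c(OC)c3)c(OC)c2)ccc1O | target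

**Step count**

Total: 17 steps. Longest linear sequence: 11 steps (steps 1–7 and 14–17, from aldehyde 1). The side-chain branch (steps 8–13) is 6 steps and joins at step 14.

**Steps most likely to fail**

Step 2. Ring closure may pass through the diastereomeric transition state with aryl cis to vinyl, facial control of the allyl unit by the ligand may be low, or the very electrophilic nitroacrylate may be consumed by oligomerisation before the zwitterion closes. Fallback: ring A is built by lactone-enolate aldol addition and cyclodehydration, a sequence known for 2-aryl-4-vinyltetrahydrofuran lignan intermediates. It sets out from aldehyde 1 and returns at alcohol 8. (R)-4-Vinyldihydrofuran-2(3H)-one F1 is made from (Z)-but-2-ene-1,4-diol and triethyl orthoacetate by Johnson–Claisen rearrangement with lactonisation in the flask and is resolved by chromatography on a chiral stationary phase. Its lithium enolate (LiN(i-Pr)2, THF, −78 °C) adds to 1 anti to the vinyl group to give (3R,4S)-3-{[4-(benzyloxy)-3-methoxyphenyl](hydroxy)methyl}-4-vinyldihydrofuran-2(3H)-one F2 as carbinol epimers. LiAlH4 reduces it to (2S,3S)-1-[4-(benzyloxy)-3-methoxyphenyl]-2-(hydroxymethyl)-3-vinylbutane-1,4-diol F3. Camphorsulfonic acid in CH2Cl2 then closes ring A through the benzylic cation (O1–C7) under thermodynamic control, with aryl trans to C9, giving 8; only the C9' hydroxyl can form a five-membered ring. Steps 2–5 are bypassed.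

Step 4. The equilibrium may not favour the wanted ester strongly, because each epimer carries one cis interaction, or the enolate may expel O1, reclose and drift toward the all-trans isomer with C7 inverted. Fallback: C8 is fixed by ring fusion instead of by equilibration. It sets out from cycloadduct 5 (the C3 epimer with the ester cis to vinyl, as drawn) and returns at lactone 12. NaBH4 in MeOH/THF at 0 °C reduces the activated α-nitro ester to [(2S,3R,4S)-2-[4-(benzyloxy)-3-methoxyphenyl]-3-nitro-4-vinyltetrahydrofuran-3-yl]methanol F4. Base-free cleavage of the vinyl group (K2OsO4·2H2O cat., NaIO4, THF/H2O) gives the aldehyde, which closes to the bridgehead nitro lactol F5. PhI(OAc)2 with catalytic TEMPO gives (1S,5R,6S)-6-[4-(benzyloxy)-3-methoxyphenyl]-5-nitro-3,7-dioxabicyclo[3.3.0]octan-2-one F6. Bu3SnH/AIBN in toluene at 90 °C removes the nitro group, and the bridgehead radical can only take up hydrogen to give the cis-fused bicycle 12. Steps 3–7 are bypassed.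

Step 15. Hydride delivery to the oxocarbenium ion may be less face-selective with the bulky side-chain-bearing aryl group, and the Lewis acid may reopen the new endo benzylic ether and equilibrate it to the exo isomer or ionise the benzylic silyl ether. Fallback: C7' is set by addition to an aldehyde and ring B is closed by a Williamson reaction at C9, with no benzylic cation. It sets out from lactol 11 (with aryllithium 25 from bromide 24) and returns at 27. Lactol 11 is deprotonated with LiN(SiMe3)2 in THF at −78 °C and treated with 25, which should add to the open hydroxy aldehyde form anti to C8 (Felkin–Anh) to give the (7'S) diol F7. Selective tosylation of the primary hydroxyl (TsCl, pyridine, 0 °C) gives the primary tosylate F8. NaH in THF then closes ring B by 5-exo-tet displacement at C9 with retention at C7', giving 27. Steps 7, 14 and 15 are bypassed.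

**Further compounds**

F1 | step 2 | (R)-4-vinyldihydrofuran-2(3H)-one | O=C1C[C@H](C=C)CO1
F2 | step 2 | (3R,4S)-3-{[4-(benzyloxy)-3-methoxyphenyl](hydroxy)methyl}-4-vinyldihydrofuran-2(3H)-one (carbinol epimers) | O=C1OC[C@@H](C=C)[C@@H]1C(O)c1ccc(OCc2ccccc2)c(OC)c1
F3 | step 2 | (2S,3S)-1-[4-(benzyloxy)-3-methoxyphenyl]-2-(hydroxymethyl)-3-vinylbutane-1,4-diol (carbinol epimers) | OC[C@@H](C=C)[C@@H](CO)C(O)c1ccc(OCc2ccccc2)c(OC)c1
F4 | step 4 | [(2S,3R,4S)-2-[4-(benzyloxy)-3-methoxyphenyl]-3-nitro-4-vinyltetrahydrofuran-3-yl]methanol | COc1cc([C@@H]2OC[C@@H](C=C)[C@]2(CO)[N+](=O)[O-])ccc1OCc1ccccc1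
F5 | step 4 | (1S,5R,6S)-6-[4-(benzyloxy)-3-methoxyphenyl]-5-nitro-3,7-dioxabicyclo[3.3.0]octan-2-ol (anomers) | COc1cc([C@@H]2OC[C@@H]3[C@@]2([N+](=O)[O-])COC3O)ccc1OCc1ccccc1
F6 | step 4 | (1S,5R,6S)-6-[4-(benzyloxy)-3-methoxyphenyl]-5-nitro-3,7-dioxabicyclo[3.3.0]octan-2-one | COc1cc([C@@H]2OC[C@@H]3[C@@]2([N+](=O)[O-])COC3=O)ccc1OCc1ccccc1
F7 | step 15 | (7'S) diol: ring A of 8 with the vinyl group replaced by (S)-CH(OH)-aryl, aryl = the side-chain-bearing syringyl group of 24 | COc1cc([C@@H]2OC[C@H]([C@H]2CO)[C@H](O)c2cc(OC)c(O[C@H](CO[Si](C)(C)C(C)(C)C)[C@H](O[Si](C)(C)C(C)(C)C)c3cc(OC)c(OCc4ccccc4)c(OC)c3)c(OC)c2)ccc1OCc1ccccc1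
F8 | step 15 | primary p-toluenesulfonate of F7 at C9 | COc1cc([C@@H]2OC[C@H]([C@H]2COS(=O)(=O)c2ccc(C)cc2)[C@H](O)c2cc(OC)c(O[C@H](CO[Si](C)(C)C(C)(C)C)[C@H](O[Si](C)(C)C(C)(C)C)c3cc(OC)c(OCc4ccccc4)c(OC)c3)c(OC)c2)ccc1OCc1ccccc1
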